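The route rests on cutting the side chain between C3′ (vinyl CH) and C4′ (ketone carbon) of the (Z)-4-oxodec-2-enoate. A neutral Pd-catalysed acyl Stille coupling of heptanoyl chloride with the (Z)-β-tributylstannylacrylate of the complete bicyclic core (tetrahydropyran fused to the δ-lactone, C3 acetate in place) forms this bond last and gives the target directly. The step exploits the cis-1,4-dicarbonyl array C1′(=O)–C2′=C3′–C4′(=O): the C1′ ester oxygen chelates tin and holds the Z geometry, which is transferred with retention, while the free Z-keto acid (a hydroxybutenolide pseudo-acid) is never needed. The core comes from an auxiliary-controlled aldol, a Z-alkenyllithium/Weinreb coupling and a hydroxyl-directed epoxidation/6-exo epoxide-opening cascade.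

Key step: step 19

Remark: core atoms are numbered C1 (lactone carbonyl) to C9 (methyl on C8) and side-chain atoms C1′ to C10′; the target is taken as (2R,3S,4S,5S,6R,7R,8S,2′Z) as its SMILES reads; simple reagents are not numbered.

Step 1
Reactants: 1 methyl (S)-3-hydroxy-2-methylpropanoate
Product: 2 methyl (S)-3-(tert-butyldimethylsilyloxy)-2-methylpropanoate
Conditions: TBSCl, imidazole, DMF, 0 °C to rt
Reagents that add atoms: tert-butyldimethylsilyl chloride, CC(C)(C)[Si](C)(C)Cl
Why: Standard imidazole-promoted silylation (silyl ether protection) of the primary alcohol; the C2 stereocentre comes unchanged from the chiral pool.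

Step 2
Reactants: 2 methyl (S)-3-(tert-butyldimethylsilyloxy)-2-methylpropanoate
Product: 3 (S)-3-(tert-butyldimethylsilyloxy)-2-methylpropanal
Conditions: DIBAL-H (1.05 equiv), CH2Cl2, −78 °C; Rochelle salt work-up; used at once
Reagents that add atoms: none
Why: Partial DIBAL-H reduction of an ester at −78 °C stops at the aldehyde through the stable aluminium hemiacetal, and the neutral work-up with immediate use avoids epimerisation of the α-stereocentre.

Step 3
Reactants: 3 (S)-3-(tert-butyldimethylsilyloxy)-2-methylpropanal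
Product: 4 (R,Z)-tert-butyl[(4-iodo-2-methylpent-3-en-1-yl)oxy]dimethylsilane
Conditions: EtPPh3I, n-BuLi, THF, rt; I2, −78 °C; NaHMDS, −20 °C; then 3, −78 °C to rt
Reagents that add atoms: ethyltriphenylphosphonium iodide, CC[P+](c1ccccc1)(c1ccccc1)c1ccccc1.[I-]; iodine, II
Why: Stork–Zhao olefination: the non-stabilised α-iodo ylide reacts under kinetic Wittig control to give the (Z)-2-iodoalkene, which places iodine (the later attachment point of C5) cis to the C2 chain.

Step 4
Reactants: 5 ethyl (S)-lactate
Product: 6 ethyl (S)-2-(tert-butyldimethylsilyloxy)propanoate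
Conditions: TBSCl, imidazole, DMF, 0 °C to rt
Reagents that add atoms: tert-butyldimethylsilyl chloride, CC(C)(C)[Si](C)(C)Cl
Why: Standard silyl ether protection of the secondary alcohol; the lactate stereocentre (later C8) is untouched.

Step 5
Reactants: 6 ethyl (S)-2-(tert-butyldimethylsilyloxy)propanoate
Product: 7 (S)-2-(tert-butyldimethylsilyloxy)propanal
Conditions: DIBAL-H (1.05 equiv), Et2O/hexane, −78 °C; Rochelle salt work-up; used at once
Reagents that add atoms: none
Why: Partial DIBAL-H reduction of the ester through the aluminium hemiacetal gives the α-silyloxy aldehyde without racemisation when it is kept cold and used directly.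

Step 6
Reactants: 7 (S)-2-(tert-butyldimethylsilyloxy)propanal; 8 (R)-4-benzyl-3-propionyloxazolidin-2-one
Product: 10 (R)-4-benzyl-3-[(2R,3R,4S)-4-(tert-butyldimethylsilyloxy)-3-hydroxy-2-methylpentanoyl]oxazolidin-2-one, via Z-boron enolate 9 (not isolated)
Conditions: n-Bu2BOTf, i-Pr2NEt, CH2Cl2, −78 to 0 °C; then 7, −78 to 0 °C; pH 7 buffer, MeOH, H2O2, 0 °C
Reagents that add atoms: none
Why: Evans syn-aldol: the Z-boron enolate reacts through a closed Zimmerman–Traxler chair with the auxiliary carbonyl dipole opposed, so the (R)-benzyl auxiliary sets C6 (R) and C7 (R) (6,7-syn) under reagent control, while C8 comes from lactate and the 7,8-anti (Felkin–Anh) relationship is not opposed by the aldehyde.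

Step 7
Reactants: 10 (R)-4-benzyl-3-[(2R,3R,4S)-4-(tert-butyldimethylsilyloxy)-3-hydroxy-2-methylpentanoyl]oxazolidin-2-one
Product: 11 (2R,3R,4S)-4-(tert-butyldimethylsilyloxy)-3-hydroxy-N-methoxy-N,2-dimethylpentanamide
Conditions: MeNHOMe·HCl, AlMe3, CH2Cl2, −20 to 0 °C
Reagents that add atoms: N,O-dimethylhydroxylamine hydrochloride, CNOC.Cl
Why: Aluminium-amide transamination (Weinreb amide formation) of the N-acyloxazolidinone, assisted by the free β-hydroxyl, exchanges the auxiliary without epimerising C6.

Step 8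
Reactants: 11 (2R,3R,4S)-4-(tert-butyldimethylsilyloxy)-3-hydroxy-N-methoxy-N,2-dimethylpentanamide
Product: 12 (2R,3R,4S)-3-(benzyloxy)-4-(tert-butyldimethylsilyloxy)-N-methoxy-N,2-dimethylpentanamide
Conditions: BnOC(=NH)CCl3, TfOH (cat.), cyclohexane/CH2Cl2, 0 °C to rt
Reagents that add atoms: benzyl 2,2,2-trichloroacetimidate, N=C(OCc1ccccc1)C(Cl)(Cl)Cl
Why: Acid-catalysed O-benzylation with the trichloroacetimidate protects the C7 hydroxyl without base, so neither retro-aldol cleavage nor silyl migration can occur.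

Step 9
Reactants: 4 (R,Z)-tert-butyl[(4-iodo-2-methylpent-3-en-1-yl)oxy]dimethylsilane; 12 (2R,3R,4S)-3-(benzyloxy)-4-(tert-butyldimethylsilyloxy)-N-methoxy-N,2-dimethylpentanamide
Product: 14 (2R,3Z,6R,7R,8S)-7-(benzyloxy)-1,8-bis(tert-butyldimethylsilyloxy)-2,4,6-trimethylnon-3-en-5-one, via alkenyllithium 13 (not isolated)
Conditions: 4, t-BuLi (2.1 equiv), Et2O, −78 °C; then 12, −78 to −20 °C; aq. NH4Cl
Reagents that add atoms: none
Why: Iodine–lithium exchange proceeds with retention to a configurationally stable alkenyllithium, and the Weinreb ketone synthesis stops at the ketone through the chelated tetrahedral intermediate, giving the Z-enone with C5 cis to C2 and all four stereocentres untouched.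

Step 10
Reactants: 14 (2R,3Z,6R,7R,8S)-7-(benzyloxy)-1,8-bis(tert-butyldimethylsilyloxy)-2,4,6-trimethylnon-3-en-5-one
Product: 15 (2R,3Z,5S,6S,7R,8S)-7-(benzyloxy)-1,8-bis(tert-butyldimethylsilyloxy)-2,4,6-trimethylnon-3-en-5-ol
Conditions: Zn(BH4)2, Et2O, −30 °C
Reagents that add atoms: none
Why: Chelation-controlled 1,2-reduction: zinc bridges the C5 carbonyl and the C7 benzyloxy oxygen in a six-membered chelate and hydride adds to the face away from the pseudo-axial C6 methyl, which should give the 5,6-syn/5,7-syn alcohol (C5 S).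

Step 11
Reactants: 15 (2R,3Z,5S,6S,7R,8S)-7-(benzyloxy)-1,8-bis(tert-butyldimethylsilyloxy)-2,4,6-trimethylnon-3-en-5-ol
Product: 16 (2R,3Z,5S,6S,7R,8S)-7-(benzyloxy)-2,4,6-trimethylnon-3-ene-1,5,8-triol
Conditions: TBAF, THF, rt
Reagents that add atoms: none
Why: Fluoride-mediated cleavage of both silyl ethers frees the C1 and C8 hydroxyls before any acid- or base-sensitive epoxide is present; no stereocentre is affected.

Step 12
Reactants: 16 (2R,3Z,5S,6S,7R,8S)-7-(benzyloxy)-2,4,6-trimethylnon-3-ene-1,5,8-triol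
Product: 18 (2S,3S)-3-[(2R,3S,4S,5R,6S)-5-(benzyloxy)-3-hydroxy-2,4,6-trimethyloxan-2-yl]-2-methylpropane-1,3-diol, via cis-epoxide 17 (not isolated)
Conditions: mCPBA, CH2Cl2, −20 to 0 °C; then CSA (cat.), rt
Reagents that add atoms: meta-chloroperbenzoic acid, OOC(=O)c1cccc(Cl)c1
Why: Hydroxyl-directed Prilezhaev epoxidation of the Z-allylic alcohol in its A(1,3)-strain-minimised conformer (threo delivery from C5-OH, reinforced by the homoallylic C1-OH on the same face) should give the cis-(3S,4R)-epoxide, which the C8 hydroxyl opens under acid by 6-exo-tet attack at the tertiary C4 with inversion through an all-equatorial chair, fixing C3 and C4 and closing the tetrahydropyran.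

Step 13
Reactants: 18 (2S,3S)-3-[(2R,3S,4S,5R,6S)-5-(benzyloxy)-3-hydroxy-2,4,6-trimethyloxan-2-yl]-2-methylpropane-1,3-diol
Product: 21 7-O-benzyl-3-hydroxy bicyclic δ-lactone (core of the target with OH at C3 and OBn at C7), via hydroxy aldehyde 19 (not isolated), via lactol 20 (not isolated)
Conditions: TEMPO (cat.), PhI(OAc)2, CH2Cl2, rt
Reagents that add atoms: none
Why: Oxoammonium (TEMPO) oxidation is selective for the primary C1 alcohol, the aldehyde is trapped by the equatorial C5 hydroxyl as the six-membered lactol, and this is oxidised on to the trans-fused δ-lactone while the hindered secondary C3 hydroxyl is left.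

Step 14
Reactants: 21 7-O-benzyl-3-hydroxy bicyclic δ-lactone
Product: 22 7-O-benzyl bicyclic lactone 3-acetate
Conditions: Ac2O, pyridine, DMAP (cat.), CH2Cl2, 0 °C to rt
Reagents that add atoms: acetic anhydride, CC(=O)OC(C)=O
Why: DMAP-catalysed acetylation of the only free hydroxyl installs the C3 acetate; mild base at low temperature avoids β-elimination of the β-acyloxy lactone.

Step 15
Reactants: 22 7-O-benzyl bicyclic lactone 3-acetate
Product: 23 core alcohol (3-acetoxy-7-hydroxy bicyclic lactone, all stereocentres as in the target)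
Conditions: H2 (1 atm), Pd(OH)2/C, EtOAc, rt
Reagents that add atoms: none
Why: Hydrogenolysis of the benzyl ether frees the C7 hydroxyl; lactone and acetate are inert under these neutral conditions.

Step 16
Reactants: 24 ethyl propiolate
Product: 25 ethyl (Z)-3-(tributylstannyl)acrylate
Conditions: Bu3SnH, Et3B (cat.), trace air, toluene, −78 to −40 °C; chromatography
Reagents that add atoms: tributyltin hydride, CCCC[SnH](CCCC)CCCC
Why: Radical hydrostannation: the stannyl radical adds to the terminal alkyne carbon and kinetic anti H-atom transfer to the vinyl radical at low temperature should favour the Z-β-stannyl acrylate, which is separated from minor isomers.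

Step 17
Reactants: 25 ethyl (Z)-3-(tributylstannyl)acrylate
Product: 26 (Z)-3-(tributylstannyl)acrylic acid
Conditions: LiOH, THF/H2O, 0 °C to rt; cold dilute HCl to pH 4
Reagents that add atoms: lithium hydroxide, [Li+].[OH-]
Why: Saponification of the ethyl ester; the electron-poor alkenylstannane resists protodestannylation during brief cold acidification and the Z geometry is kept.

Step 18
Reactants: 23 core alcohol; 26 (Z)-3-(tributylstannyl)acrylic acid
Product: 28 (Z)-3-(tributylstannyl)acrylate of the core alcohol at O7, via mixed anhydride 27 (not isolated)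
Conditions: 2-methyl-6-nitrobenzoic anhydride, Et3N, DMAP, CH2Cl2, rt
Reagents that add atoms: none
Why: Mixed-anhydride esterification (DMAP acyl transfer) acylates the hindered equatorial C7 hydroxyl at room temperature without touching the C–Sn bond or the Z geometry.

Step 19
Reactants: 28 (Z)-3-(tributylstannyl)acrylate of the core alcohol; 29 heptanoyl chloride
Product: 30 botcinin J
Conditions: 29 (1.5 equiv), Pd2(dba)3 (5 mol %), AsPh3 (20 mol %), THF, 23–40 °C, dark
Reagents that add atoms: none
Why: Pd(0) inserts into the C–Cl bond of 29 to give an acylpalladium(II) chloride, the alkenyl group of 28 is transferred from tin to palladium, and reductive elimination forms the C3′–C4′ bond and releases Bu3SnCl. The closest known reaction type is the acyl Stille ketone synthesis, which is established for acid chlorides with β-stannylacrylates. No ring is closed and no stereocentre is formed; the only stereochemical element, the C2′=C3′ geometry, is carried over with retention from the stannane, which is held Z by the C1′=O→Sn chelate. The step needs chemoselectivity for the acid chloride over the lactone, acetate and enoate carbonyls, which is secured because only the C–Cl bond adds oxidatively to Pd(0) under neutral conditions. It also needs the Z-enedione to survive, which is secured by the absence of base, amine and nucleophilic phosphine (AsPh3 as ligand), exclusion of light and a temperature near ambient, the latter also suppressing decarbonylation of the acylpalladium. Because the ester is already in place, the Z-keto acid, which would close to its hydroxybutenolide pseudo-acid and esterify as a pseudo-ester, is never formed.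

Compound list
1 | methyl (S)-3-hydroxy-2-methylpropanoate | COC(=O)[C@@H](C)CO | starting material
2 | methyl (S)-3-(tert-butyldimethylsilyloxy)-2-methylpropanoate | COC(=O)[C@@H](C)CO[Si](C)(C)C(C)(C)C | intermediate
3 | (S)-3-(tert-butyldimethylsilyloxy)-2-methylpropanal | O=C[C@@H](C)CO[Si](C)(C)C(C)(C)C | intermediate
4 | (R,Z)-tert-butyl[(4-iodo-2-methylpent-3-en-1-yl)oxy]dimethylsilane | I/C(C)=C\[C@@H](C)CO[Si](C)(C)C(C)(C)C | intermediate
5 | ethyl (S)-lactate | C[C@H](O)C(=O)OCC | starting material
6 | ethyl (S)-2-(tert-butyldimethylsilyloxy)propanoate | C[C@H](O[Si](C)(C)C(C)(C)C)C(=O)OCC | intermediate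
7 | (S)-2-(tert-butyldimethylsilyloxy)propanal | C[C@H](O[Si](C)(C)C(C)(C)C)C=O | intermediate
8 | (R)-4-benzyl-3-propionyloxazolidin-2-one | CCC(=O)N1[C@H](Cc2ccccc2)COC1=O | starting material
9 | (Z)-dibutylboron enolate of 8 | CCCCB(CCCC)O/C(=C\C)N1[C@H](Cc2ccccc2)COC1=O | intermediate
10 | (R)-4-benzyl-3-[(2R,3R,4S)-4-(tert-butyldimethylsilyloxy)-3-hydroxy-2-methylpentanoyl]oxazolidin-2-one | C[C@H](O[Si](C)(C)C(C)(C)C)[C@H](O)[C@@H](C)C(=O)N1[C@H](Cc2ccccc2)COC1=O | intermediate
11 | (2R,3R,4S)-4-(tert-butyldimethylsilyloxy)-3-hydroxy-N-methoxy-N,2-dimethylpentanamide | C[C@H](O[Si](C)(C)C(C)(C)C)[C@H](O)[C@@H](C)C(=O)N(C)OC | intermediate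
12 | (2R,3R,4S)-3-(benzyloxy)-4-(tert-butyldimethylsilyloxy)-N-methoxy-N,2-dimethylpentanamide | C[C@H](O[Si](C)(C)C(C)(C)C)[C@H](OCc1ccccc1)[C@@H](C)C(=O)N(C)OC | intermediate
13 | alkenyllithium from 4 (Li in place of I, geometry retained, Li cis to C2) | [Li]/C(C)=C\[C@@H](C)CO[Si](C)(C)C(C)(C)C | intermediate
14 | (2R,3Z,6R,7R,8S)-7-(benzyloxy)-1,8-bis(tert-butyldimethylsilyloxy)-2,4,6-trimethylnon-3-en-5-one | C[C@H](O[Si](C)(C)C(C)(C)C)[C@H](OCc1ccccc1)[C@@H](C)C(=O)/C(C)=C\[C@@H](C)CO[Si](C)(C)C(C)(C)C | intermediate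
15 | (2R,3Z,5S,6S,7R,8S)-7-(benzyloxy)-1,8-bis(tert-butyldimethylsilyloxy)-2,4,6-trimethylnon-3-en-5-ol | C[C@H](O[Si](C)(C)C(C)(C)C)[C@H](OCc1ccccc1)[C@@H](C)[C@H](O)/C(C)=C\[C@@H](C)CO[Si](C)(C)C(C)(C)C | intermediate
16 | (2R,3Z,5S,6S,7R,8S)-7-(benzyloxy)-2,4,6-trimethylnon-3-ene-1,5,8-triol | C[C@H](O)[C@H](OCc1ccccc1)[C@@H](C)[C@H](O)/C(C)=C\[C@@H](C)CO | intermediate
17 | (2S,3S,4R,5S,6S,7R,8S)-7-(benzyloxy)-3,4-epoxy-2,4,6-trimethylnonane-1,5,8-triol (cis-epoxide) | C[C@H](O)[C@H](OCc1ccccc1)[C@@H](C)[C@H](O)[C@@]1(C)O[C@H]1[C@@H](C)CO | intermediate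
18 | (2S,3S)-3-[(2R,3S,4S,5R,6S)-5-(benzyloxy)-3-hydroxy-2,4,6-trimethyloxan-2-yl]-2-methylpropane-1,3-diol (C1-OH, C3-OH, C5-OH free, C7-OBn) | C[C@@H]1O[C@](C)([C@@H](O)[C@@H](C)CO)[C@@H](O)[C@H](C)[C@H]1OCc1ccccc1 | intermediate
19 | C1 aldehyde of 18 (other centres as in 18) | C[C@@H]1O[C@](C)([C@@H](O)[C@@H](C)C=O)[C@@H](O)[C@H](C)[C@H]1OCc1ccccc1 | intermediate
20 | bicyclic lactol (C1 hemiacetal of 21, both C1 epimers) | c1ccccc1CO[C@@H]1[C@@H](C)[C@@H]2OC(O)[C@H](C)[C@H](O)[C@@]2(C)O[C@H]1C | intermediate
21 | 7-O-benzyl-3-hydroxy bicyclic δ-lactone (stereocentres as in 30) | c1ccccc1CO[C@@H]1[C@@H](C)[C@@H]2OC(=O)[C@H](C)[C@H](O)[C@@]2(C)O[C@H]1C | intermediate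
22 | 7-O-benzyl bicyclic lactone 3-acetate (stereocentres as in 30) | c1ccccc1CO[C@@H]1[C@@H](C)[C@@H]2OC(=O)[C@H](C)[C@H](OC(C)=O)[C@@]2(C)O[C@H]1C | intermediate
23 | core alcohol, (2R,3S,4S,5S,6R,7R,8S)-3-acetoxy-7-hydroxy bicyclic lactone (30 without the C7 acyl group) | O[C@@H]1[C@@H](C)[C@@H]2OC(=O)[C@H](C)[C@H](OC(C)=O)[C@@]2(C)O[C@H]1C | intermediate
24 | ethyl propiolate | C#CC(=O)OCC | starting material
25 | ethyl (Z)-3-(tributylstannyl)acrylate | CCCC[Sn](CCCC)(CCCC)/C=C\C(=O)OCC | intermediate
26 | (Z)-3-(tributylstannyl)acrylic acid | CCCC[Sn](CCCC)(CCCC)/C=C\C(=O)O | intermediate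
27 | mixed anhydride of 26 with 2-methyl-6-nitrobenzoic acid | CCCC[Sn](CCCC)(CCCC)/C=C\C(=O)OC(=O)c1c(C)cccc1[N+](=O)[O-] | intermediate
28 | (Z)-3-(tributylstannyl)acrylate of 23 at O7 | CCCC[Sn](CCCC)(CCCC)/C=C\C(=O)O[C@@H]1[C@@H](C)[C@@H]2OC(=O)[C@H](C)[C@H](OC(C)=O)[C@@]2(C)O[C@H]1C | intermediate
29 | heptanoyl chloride | CCCCCCC(=O)Cl | starting material
30 | botcinin J | CCCCCCC(=O)/C=C\C(=O)O[C@@H]1[C@@H](C)[C@@H]2OC(=O)[C@H](C)[C@H](OC(C)=O)[C@@]2(C)O[C@H]1C | target

Total step count: 19. Longest linear sequence: 14 steps (5 to 30 through steps 4–15, 18 and 19).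

Steps most likely to fail

Step 19. The Z-enedione may isomerise to E under palladium, the acylpalladium may decarbonylate, or transmetalation of the chelated, electron-poor stannane may be slow enough for protodestannylation to take over. The fallback sets out from 23 and returns at 30. Esterification with propiolic acid (DCC, cat. DMAP, CH2Cl2, −20 °C) would give the core propiolate F1. Its zinc alkynylide (Me2Zn, cat. ProPhenol, toluene, 4 °C) would add to heptanal and form the same C3′–C4′ bond as the propargylic alcohol F2 (both C4′ epimers). Dess–Martin oxidation would give the ynone F3, and Lindlar semihydrogenation (Pd/CaCO3/Pb, quinoline, H2, EtOAc, 0 °C) would deliver 30 by syn addition of hydrogen.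

Step 12. Substrate control may give poor facial selectivity in the directed epoxidation if the C2 stereocentre or the remote hydroxyls compete with the C5 hydroxyl. The fallback sets out from 15 and returns at 18. Silylation of C5-OH (TESOTf, 2,6-lutidine, CH2Cl2, −78 °C) would give the tris-silyl ether F4. A reagent-controlled Shi epoxidation with the enantiomer of the fructose-derived ketone catalyst (from L-sorbose, chosen by the spiro transition-state model; Oxone, K2CO3, MeCN/DMM/buffer, 0 °C) would give the silylated cis-(3S,4S)-epoxide F5. Buffered TBAF/AcOH would remove all three silyl groups to 17, which CSA would close to 18 as in the main route.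

Step 9. Addition of the hindered alkenyllithium to the α-branched Weinreb amide may be slow, allowing enolisation at C6 or loss of alkene geometry on warming. The fallback sets out from 12 and returns at 15. DIBAL-H reduction (THF, −78 °C) would give the aldehyde F6. A Nozaki–Hiyama–Kishi coupling with 4 (CrCl2, cat. NiCl2, DMSO, rt) would add the alkenyl group with retention of geometry and Felkin–Anh control, giving 15 directly so that step 10 is skipped. Any C5 epimer would be oxidised to 14 and reduced as in step 10.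

Further compounds
F1 | step 19 | propiolate ester of 23 at O7 | C#CC(=O)O[C@@H]1[C@@H](C)[C@@H]2OC(=O)[C@H](C)[C@H](OC(C)=O)[C@@]2(C)O[C@H]1C
F2 | step 19 | 4′-hydroxydec-2′-ynoate of 23 (C4′ epimers) | CCCCCCC(O)C#CC(=O)O[C@@H]1[C@@H](C)[C@@H]2OC(=O)[C@H](C)[C@H](OC(C)=O)[C@@]2(C)O[C@H]1C
F3 | step 19 | 4′-oxodec-2′-ynoate of 23 | CCCCCCC(=O)C#CC(=O)O[C@@H]1[C@@H](C)[C@@H]2OC(=O)[C@H](C)[C@H](OC(C)=O)[C@@]2(C)O[C@H]1C
F4 | step 12 | C5-O-triethylsilyl ether of 15 | C[C@H](O[Si](C)(C)C(C)(C)C)[C@H](OCc1ccccc1)[C@@H](C)[C@H](O[Si](CC)(CC)CC)/C(C)=C\[C@@H](C)CO[Si](C)(C)C(C)(C)C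
F5 | step 12 | cis-(3S,4S)-epoxide of F4 | C[C@H](O[Si](C)(C)C(C)(C)C)[C@H](OCc1ccccc1)[C@@H](C)[C@H](O[Si](CC)(CC)CC)[C@@]1(C)O[C@H]1[C@@H](C)CO[Si](C)(C)C(C)(C)C
F6 | step 9 | (2R,3R,4S)-3-(benzyloxy)-4-(tert-butyldimethylsilyloxy)-2-methylpentanal | C[C@H](O[Si](C)(C)C(C)(C)C)[C@H](OCc1ccccc1)[C@@H](C)C=O
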